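The cyclohexene ring is cut at C4–C5. Read backwards, C5=C6 is the enol triflate of a C6 ketone, so C4(OH)–C5–C6(=O) is an aldol unit; quaternary C1 leaves C5 as the only enolisable position, and the C3 carbinol can steer C4. An acyclic (R)-α-silyloxy aldehyde bearing a vinyl ketone is therefore closed in one flask by conjugate hydrosilylation and silyl-transfer Mukaiyama aldol addition, which forms the ring, sets C4 trans to C3 and protects O4. The derived enol triflate is joined at C6–C7 to a C31 polyenyl boronate built from crocetin dialdehyde and a geranyl ylide.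

Key step: step 6

Remark: carotenoid numbering is used (ring C1 gem-dimethyl, C2 CH2, C3 and C4 carbinols, C5 methyl-bearing alkene carbon, C6 chain-bearing alkene carbon, chain from C7; primed numbers for the open-chain end). The target is (3R,4R), trans-diol, all-E. (S)-Glycidol, crocetin dialdehyde, geranyl bromide and all reagents are taken as commercial.

Step 1
Reactants: 1 isobutyric acid; 2 (S)-glycidol
Product: 4 (5R)-5-(hydroxymethyl)-3,3-dimethyloxolan-2-one, via dihydroxy acid 3 (not isolated)
Conditions: LiN(iPr)2 (3.1 equiv), THF, 0 → 45 °C; then 2, 0 → 23 °C; 3 M HCl, 23 °C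
Reagents that add atoms: none
Why: Epoxide opening by the dilithiated carboxylic acid at the terminal CH2 of the glycidol alkoxide forms C1–C2 without touching the carbinol stereocentre (the Payne rearrangement of glycidol is degenerate and returns the same enantiomer), and acidification closes the γ-lactone, helped by the gem-dimethyl effect.

Step 2
Reactants: 4 (5R)-5-(hydroxymethyl)-3,3-dimethyloxolan-2-one
Product: 5 (4R)-4,5-dihydroxy-N-methoxy-N,2,2-trimethylpentanamide
Conditions: MeNH(OMe)·HCl (3 equiv), iPrMgCl (7 equiv), THF, −20 → 0 °C; aq. NH4Cl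
Reagents that add atoms: N,O-dimethylhydroxylamine hydrochloride, CNOC.Cl
Why: Weinreb amide formation: the chloromagnesium amide made in the flask opens the lactone by acyl substitution, which frees the C3 hydroxyl and leaves its stereocentre untouched.

Step 3
Reactants: 5 (4R)-4,5-dihydroxy-N-methoxy-N,2,2-trimethylpentanamide
Product: 6 (4R)-N-methoxy-N,2,2-trimethyl-4,5-bis(triethylsilyloxy)pentanamide
Conditions: Et3SiCl (2.4 equiv), imidazole, DMF, 0 → 23 °C
Reagents that add atoms: chlorotriethylsilane, CC[Si](Cl)(CC)CC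
Why: Imidazole-promoted silyl ether formation on the primary and the secondary hydroxyl, run promptly so that the γ-hydroxy amide cannot relactonise; no stereocentre is involved.

Step 4
Reactants: 6 (4R)-N-methoxy-N,2,2-trimethyl-4,5-bis(triethylsilyloxy)pentanamide
Product: 7 (6R)-4,4-dimethyl-6,7-bis(triethylsilyloxy)hept-1-en-3-one
Conditions: CH2=CHMgBr (3 equiv), THF, 0 → 23 °C; inverse quench into cold aq. NH4Cl
Reagents that add atoms: vinylmagnesium bromide, C=C[Mg]Br
Why: Weinreb ketone synthesis: the Grignard reagent adds once because the magnesium-chelated tetrahedral intermediate survives until the quench, and the inverse quench keeps the liberated amine from adding to the new enone.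

Step 5
Reactants: 7 (6R)-4,4-dimethyl-6,7-bis(triethylsilyloxy)hept-1-en-3-one
Product: 8 (2R)-4,4-dimethyl-5-oxo-2-(triethylsilyloxy)hept-6-enal
Conditions: (COCl)2, DMSO, CH2Cl2, −78 → −30 °C; Et3N, → 0 °C; used at once
Reagents that add atoms: none
Why: Swern oxidation applied directly to the bis-silyl ether: the chlorodimethylsulfonium ion attacks the less hindered primary silyl ether oxygen, so only the primary carbinol carbon (C4) is oxidised while the secondary silyl ether and the C3 stereocentre are kept.

Step 6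
Reactants: 8 (2R)-4,4-dimethyl-5-oxo-2-(triethylsilyloxy)hept-6-enal
Product: 10 (2R,3R,4R)-2,6,6-trimethyl-3,4-bis(triethylsilyloxy)cyclohexan-1-one, via silyl enol ether 9 (not isolated)
Conditions: Et3SiH (1.05 equiv), Pt2[(CH2=CHSiMe2)2O]3 (0.1 mol % Pt), toluene, 23 °C; then CH2Cl2, −78 °C, Tf2NH (5 mol %); Et3N quench
Reagents that add atoms: triethylsilane, CC[SiH](CC)CC
Why: Zerovalent platinum catalyses 1,4-hydrosilylation of the s-cis vinyl ketone to the (Z)-silyl enol ether 9; Tf2NH then forms Et3SiNTf2, which silylates the aldehyde oxygen and triggers attack of enol carbon C5 on aldehyde carbon C4 with silyl transfer, so the C4–C5 bond, the ring and the O4 silyl ether arise in one flask. The closest known reaction types are the reductive (conjugate hydrosilylation) aldol sequence and the silyl triflimide-catalysed intramolecular Mukaiyama aldol reaction. The six-membered ring closes in the 6-(enolendo)-exo-trig mode. The new stereocentre C4 is controlled by the C3 stereocentre and the C1 gem-dimethyl group: in the open chair-like transition state the C3 silyloxy group should lie equatorial (anti to the forming bond, as in the polar 1,2-induction model, and clear of the axial C1 methyl) and the silylated carbonyl oxygen antiperiplanar to the enol double bond, hence equatorial, which should give the 3,4-trans (3R,4R) product; the C5 methyl centre (expected equatorial) is erased in step 7. The step needs conjugate hydrosilylation of the enone in the presence of the aldehyde and an open rather than chelated transition state; the platinum/trialkylsilane system, the non-chelating silyl groups and the absence of base (which also protects the epimerisable C3 centre) are meant to secure this.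

Step 7
Reactants: 10 (2R,3R,4R)-2,6,6-trimethyl-3,4-bis(triethylsilyloxy)cyclohexan-1-one
Product: 12 (3R,4R)-2,6,6-trimethyl-3,4-bis(triethylsilyloxy)cyclohex-1-en-1-yl trifluoromethanesulfonate, via potassium enolate 11 (not isolated)
Conditions: KN(SiMe3)2, THF, −78 °C; PhNTf2, −78 → 0 °C; aq. NH4Cl
Reagents that add atoms: N-phenylbis(trifluoromethanesulfonimide), O=S(=O)(N(c1ccccc1)S(=O)(=O)C(F)(F)F)C(F)(F)F
Why: Enol triflate formation from the potassium enolate: C5 carries the only α-hydrogen (C1 is quaternary), so the C5=C6 regiochemistry is fixed, and the equatorial C4 silyloxy group is poorly aligned for β-elimination at low temperature.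

Step 8
Reactants: 13 geranyl bromide
Product: 14 geranyltriphenylphosphonium bromide
Conditions: PPh3, toluene, 23 → 50 °C
Reagents that add atoms: triphenylphosphine, c1ccc(cc1)P(c1ccccc1)c1ccccc1
Why: SN2 quaternisation of the phosphine by the allylic bromide (phosphonium salt formation) with retention of the E-trisubstituted alkene.

Step 9
Reactants: 14 geranyltriphenylphosphonium bromide; 15 crocetin dialdehyde
Product: 18 apo-8'-lycopenal (all-E C30 aldehyde), via ylide 16 (not isolated), via 16Z aldehyde 17 (not isolated)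
Conditions: 15 (3 equiv), NaOMe, CH2Cl2–MeOH, 0 → 23 °C; then I2 (1 mol %), CH2Cl2, daylight; crystallisation
Reagents that add atoms: none
Why: Wittig olefination of one aldehyde group of the symmetrical dialdehyde (used in excess to favour mono-olefination) by the allylic ylide, then iodine-catalysed Z to E equilibration so that the new C7'=C8' bond ends E.

Step 10
Reactants: 18 apo-8'-lycopenal
Product: 19 (all-E)-C31 polyenyl pinacol boronate
Conditions: Cl2CHBpin (2 equiv), CrCl2 (8 equiv), LiI (4 equiv), THF, 23 °C, dark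
Reagents that add atoms: 2-(dichloromethyl)-4,4,5,5-tetramethyl-1,3,2-dioxaborolane, ClC(Cl)B1OC(C)(C)C(C)(C)O1
Why: Takai–Utimoto olefination: the geminal dichromium boronate adds to the aldehyde and eliminates to the (E)-alkenyl boronate, which sets the C7=C8 geometry.

Step 11
Reactants: 12 (3R,4R)-2,6,6-trimethyl-3,4-bis(triethylsilyloxy)cyclohex-1-en-1-yl trifluoromethanesulfonate; 19 C31 polyenyl pinacol boronate
Product: 20 (3R,4R)-3,4-bis(triethylsilyloxy)-β,ψ-carotene
Conditions: Pd(OAc)2 (5 mol %), SPhos (10 mol %), K3PO4 (3 equiv), THF–H2O 10:1, 40 °C, argon, dark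
Reagents that add atoms: none
Why: Suzuki–Miyaura coupling of the alkenyl triflate with the alkenyl boronate forms C6–C7 with retention of both alkene geometries; the bulky electron-rich biaryl phosphine is chosen for oxidative addition at the tetrasubstituted triflate.

Step 12
Reactants: 20 (3R,4R)-3,4-bis(triethylsilyloxy)-β,ψ-carotene
Product: 21 (3R,4R)-β,ψ-carotene-3,4-diol (target)
Conditions: Bu4NF (3 equiv), AcOH (3 equiv), THF, 0 → 23 °C, dark
Reagents that add atoms: none
Why: Fluoride-mediated cleavage of both silyl ethers under acetic acid buffering, which avoids acid that could ionise the allylic C4 oxygen of the polyene; the stereocentres are unaffected.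

Compound list
1 | isobutyric acid | CC(C)C(=O)O | starting material
2 | (S)-glycidol | OC[C@H]1CO1 | starting material
3 | (4R)-4,5-dihydroxy-2,2-dimethylpentanoic acid (not isolated) | OC[C@H](O)CC(C)(C)C(=O)O | intermediate
4 | (5R)-5-(hydroxymethyl)-3,3-dimethyloxolan-2-one | OC[C@H]1CC(C)(C)C(=O)O1 | intermediate
5 | (4R)-4,5-dihydroxy-N-methoxy-N,2,2-trimethylpentanamide | OC[C@H](O)CC(C)(C)C(=O)N(C)OC | intermediate
6 | (4R)-N-methoxy-N,2,2-trimethyl-4,5-bis(triethylsilyloxy)pentanamide | CC[Si](CC)(CC)OC[C@H](O[Si](CC)(CC)CC)CC(C)(C)C(=O)N(C)OC | intermediate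
7 | (6R)-4,4-dimethyl-6,7-bis(triethylsilyloxy)hept-1-en-3-one | CC[Si](CC)(CC)OC[C@H](O[Si](CC)(CC)CC)CC(C)(C)C(=O)C=C | intermediate
8 | (2R)-4,4-dimethyl-5-oxo-2-(triethylsilyloxy)hept-6-enal | O=C[C@H](O[Si](CC)(CC)CC)CC(C)(C)C(=O)C=C | intermediate
9 | (2R,5Z)-4,4-dimethyl-2,5-bis(triethylsilyloxy)hept-5-enal (not isolated) | O=C[C@H](O[Si](CC)(CC)CC)CC(C)(C)/C(O[Si](CC)(CC)CC)=C/C | intermediate
10 | (2R,3R,4R)-2,6,6-trimethyl-3,4-bis(triethylsilyloxy)cyclohexan-1-one | O=C1[C@H](C)[C@@H](O[Si](CC)(CC)CC)[C@H](O[Si](CC)(CC)CC)CC1(C)C | intermediate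
11 | potassium enolate of 10 (not isolated) | [K+].[O-]C1=C(C)[C@@H](O[Si](CC)(CC)CC)[C@H](O[Si](CC)(CC)CC)CC1(C)C | intermediate
12 | (3R,4R)-2,6,6-trimethyl-3,4-bis(triethylsilyloxy)cyclohex-1-en-1-yl trifluoromethanesulfonate | FC(F)(F)S(=O)(=O)OC1=C(C)[C@@H](O[Si](CC)(CC)CC)[C@H](O[Si](CC)(CC)CC)CC1(C)C | intermediate
13 | geranyl bromide, (2E)-1-bromo-3,7-dimethylocta-2,6-diene | CC(C)=CCC/C(C)=C/CBr | starting material
14 | geranyltriphenylphosphonium bromide | CC(C)=CCC/C(C)=C/C[P+](c1ccccc1)(c1ccccc1)c1ccccc1.[Br-] | intermediate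
15 | crocetin dialdehyde, (all-E)-2,6,11,15-tetramethylhexadeca-2,4,6,8,10,12,14-heptaenedial | O=C/C(C)=C/C=C/C(C)=C/C=C/C=C(C)/C=C/C=C(C)/C=O | starting material
16 | geranylidenetriphenylphosphorane (not isolated) | CC(C)=CCC/C(C)=C/C=P(c1ccccc1)(c1ccccc1)c1ccccc1 | intermediate
17 | (16Z)-2,6,11,15,19,23-hexamethyltetracosa-2,4,6,8,10,12,14,16,18,22-decaenal, the 7'Z isomer of 18 (not isolated) | CC(C)=CCC/C(C)=C/C=C\C(C)=C\C=C\C(C)=C\C=C\C=C(C)\C=C\C=C(C)\C=O | intermediate
18 | apo-8'-lycopenal, (all-E)-2,6,11,15,19,23-hexamethyltetracosa-2,4,6,8,10,12,14,16,18,22-decaenal | CC(C)=CCC/C(C)=C/C=C/C(C)=C/C=C/C(C)=C/C=C/C=C(C)/C=C/C=C(C)/C=O | intermediate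
19 | 2-[(all-E)-3,7,12,16,20,24-hexamethylpentacosa-1,3,5,7,9,11,13,15,17,19,23-undecaen-1-yl]-4,4,5,5-tetramethyl-1,3,2-dioxaborolane | CC(C)=CCC/C(C)=C/C=C/C(C)=C/C=C/C(C)=C/C=C/C=C(C)/C=C/C=C(C)/C=C/B1OC(C)(C)C(C)(C)O1 | intermediate
20 | (3R,4R)-3,4-bis(triethylsilyloxy)-β,ψ-carotene | CC(C)=CCC/C(C)=C/C=C/C(C)=C/C=C/C(C)=C/C=C/C=C(C)/C=C/C=C(C)/C=C/C1=C(C)[C@@H](O[Si](CC)(CC)CC)[C@H](O[Si](CC)(CC)CC)CC1(C)C | intermediate
21 | (3R,4R)-β,ψ-carotene-3,4-diol | CC(C)=CCC/C(C)=C/C=C/C(C)=C/C=C/C(C)=C/C=C/C=C(C)/C=C/C=C(C)/C=C/C1=C(C)[C@@H](O)[C@H](O)CC1(C)C | target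

Total step count: 12. Longest linear sequence: 9 steps (steps 1 to 7, then 11 and 12).

Steps most likely to fail

Step 6. The ring closure may show poor facial selectivity at the aldehyde carbon (a twisted or closed transition state would deliver the C4 epimer), and some aldehyde may be lost to 1,2-hydrosilylation. The fallback sets C4 after ring formation by a hydroxyl-directed reduction instead of in the C–C bond formation. It sets out from 8: the closure is accepted as a C4-epimeric mixture of the bis-silyl ketone F1, which KN(SiMe3)2 and PhNTf2 convert into the enol triflate mixture F2. HF·pyridine removes both silyl groups to give the diol triflate F3, and MnO2 oxidises only the allylic C4 alcohol, so both epimers converge on the (4R)-hydroxy enone triflate F4. Me4NBH(OAc)3 in MeCN–AcOH should then deliver hydride from the C3-bound borate on the face of the C3 oxygen and give the trans-diol triflate F5. Suzuki–Miyaura coupling of F5 with 19 under the conditions of step 11 comes back to the route at 21.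

Step 11. Oxidative addition at the tetrasubstituted, doubly flanked triflate may be slow, while the decaenyl boronate is lost by protodeboronation or polyene decomposition. The fallback makes the C7=C8 bond by olefination in place of the C6–C7 cross-coupling. It sets out from 12: palladium-catalysed methoxycarbonylation (Pd(OAc)2, dppp, CO, MeOH, Et3N) gives the methyl ester F8, iBu2AlH the allylic alcohol F9, an Appel reaction (CBr4, PPh3) the bromide F10, and PPh3 the phosphonium bromide F11. The ylide of F11 (n-BuLi, THF) reacts with aldehyde 18 in a Wittig reaction, and iodine-catalysed Z to E equilibration comes back to the route at 20.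

Step 7. Deprotonation of the hindered α-hydrogen may be incomplete, and the enolate may expel the C4 silyloxide (β-elimination). The fallback makes the alkenyl electrophile without an enolate. It sets out from 10: hydrazine hydrate (EtOH, Et3N, reflux) gives the hydrazone F6, and iodine with tetramethylguanidine (Barton vinyl iodide synthesis) gives the vinyl iodide F7, in which the only available proton loss again places the alkene at C5=C6. Coupling of F7 with 19 as in step 11 comes back to the route at 20.

Further compounds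
F1 | step 6 | (4R)-2,6,6-trimethyl-3,4-bis(triethylsilyloxy)cyclohexan-1-one, mixture at C2 and C3 | O=C1C(C)C(O[Si](CC)(CC)CC)[C@H](O[Si](CC)(CC)CC)CC1(C)C
F2 | step 6 | (4R)-2,6,6-trimethyl-3,4-bis(triethylsilyloxy)cyclohex-1-en-1-yl trifluoromethanesulfonate, mixture at C3 | FC(F)(F)S(=O)(=O)OC1=C(C)C(O[Si](CC)(CC)CC)[C@H](O[Si](CC)(CC)CC)CC1(C)C
F3 | step 6 | (4R)-3,4-dihydroxy-2,6,6-trimethylcyclohex-1-en-1-yl trifluoromethanesulfonate, mixture at C3 | FC(F)(F)S(=O)(=O)OC1=C(C)C(O)[C@H](O)CC1(C)C
F4 | step 6 | (4R)-4-hydroxy-2,6,6-trimethyl-3-oxocyclohex-1-en-1-yl trifluoromethanesulfonate | FC(F)(F)S(=O)(=O)OC1=C(C)C(=O)[C@H](O)CC1(C)C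
F5 | step 6 | (3R,4R)-3,4-dihydroxy-2,6,6-trimethylcyclohex-1-en-1-yl trifluoromethanesulfonate | FC(F)(F)S(=O)(=O)OC1=C(C)[C@@H](O)[C@H](O)CC1(C)C
F6 | step 7 | hydrazone of (2R,3R,4R)-2,6,6-trimethyl-3,4-bis(triethylsilyloxy)cyclohexan-1-one | NN=C1[C@H](C)[C@@H](O[Si](CC)(CC)CC)[C@H](O[Si](CC)(CC)CC)CC1(C)C
F7 | step 7 | (3R,4R)-1-iodo-2,6,6-trimethyl-3,4-bis(triethylsilyloxy)cyclohex-1-ene | IC1=C(C)[C@@H](O[Si](CC)(CC)CC)[C@H](O[Si](CC)(CC)CC)CC1(C)C
F8 | step 11 | methyl (3R,4R)-2,6,6-trimethyl-3,4-bis(triethylsilyloxy)cyclohex-1-ene-1-carboxylate | COC(=O)C1=C(C)[C@@H](O[Si](CC)(CC)CC)[C@H](O[Si](CC)(CC)CC)CC1(C)C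
F9 | step 11 | [(3R,4R)-2,6,6-trimethyl-3,4-bis(triethylsilyloxy)cyclohex-1-en-1-yl]methanol | OCC1=C(C)[C@@H](O[Si](CC)(CC)CC)[C@H](O[Si](CC)(CC)CC)CC1(C)C
F10 | step 11 | (3R,4R)-1-(bromomethyl)-2,6,6-trimethyl-3,4-bis(triethylsilyloxy)cyclohex-1-ene | BrCC1=C(C)[C@@H](O[Si](CC)(CC)CC)[C@H](O[Si](CC)(CC)CC)CC1(C)C
F11 | step 11 | {[(3R,4R)-2,6,6-trimethyl-3,4-bis(triethylsilyloxy)cyclohex-1-en-1-yl]methyl}triphenylphosphonium bromide | [Br-].c1ccccc1[P+](c1ccccc1)(c1ccccc1)CC1=C(C)[C@@H](O[Si](CC)(CC)CC)[C@H](O[Si](CC)(CC)CC)CC1(C)C
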